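## Retrosynthetic overview

1. Target ⇒ double O-demethylation of its bis(methyl ether).
2. Central biaryl C–C bond ⇒ Ullmann homocoupling of two identical (S)-configured aryl iodides, with iodine sitting between OMe and CH3.
3. Aryl iodide ⇒ methoxy-directed ortho-lithiation/iodination of (S)-curcuphenol methyl ether.
4. (S)-Curcuphenol methyl ether ⇒ new enantioselective, branch-selective ortho-C–H alkylation of 3-methylanisole with 6-methylhepta-1,5-diene (aryl–C bond and the (S) centre in one step); the diene ⇒ Wittig reaction of pent-4-enal.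
5. Rings: none is built. Both benzene rings come from 3-methylanisole and are joined in the penultimate step.

**Assumption:** the SMILES fixes only the two (S) benzylic centres and leaves the hindered biaryl axis undefined, so the axis is not controlled; both atropisomers fit the SMILES and can be separated by HPLC at the end if one is wanted.

**Catalyst shorthand (step 2):** CpX is the binaphthyl-fused cyclopentadienyl anion (two adjacent Cp carbons bridged through CH2 groups to the 2,2'-positions of 1,1'-binaphthyl) carrying i-Pr3SiO groups at the 3,3'-positions. The precatalyst is (CpX)Sc(CH2C6H4NMe2-o)2.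

## Route

**Step 1**
Reactants: 1 pent-4-enal; 2 isopropyltriphenylphosphonium iodide
Product: 4 6-methylhepta-1,5-diene, via ylide 3 (not isolated)
Conditions: 2, n-BuLi, THF, 0 °C, 30 min; then 1, −78 °C → rt; pentane, filtration, distillation
Reagents that add atoms: none
Why: Wittig olefination, in which the non-stabilised isopropylidene ylide adds to the aldehyde and the oxaphosphetane collapses to the trisubstituted alkene; no alkene geometry issue arises because the new alkene carbon carries two methyl groups.

**Step 2**
Reactants: 4 6-methylhepta-1,5-diene; 5 3-methylanisole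
Product: 6 2-methoxy-4-methyl-1-[(2S)-6-methylhept-5-en-2-yl]benzene ((S)-curcuphenol methyl ether)
Conditions: (CpX)Sc(CH2C6H4NMe2-o)2 (5 mol %, the enantiomer that delivers (S)-6), [Ph3C][B(C6F5)4] (5 mol %), premixed in toluene; then 4 and 5 (1:1), 50 °C, 24 h
Reagents that add atoms: none
Why: Proposed new method: enantioselective, branch-selective ortho-C–H alkylation of an anisole with an unactivated 1-alkene, a fully atom-economical 1:1 addition in which the cationic trivalent scandium alkyl formed from the precatalyst and the trityl borate metalates the less hindered ortho C–H of 5 (C6, para to CH3) by methoxy-directed σ-bond metathesis, the monosubstituted alkene of 4 inserts 1,2 into the Sc–aryl bond so that the aryl group ends on C2 (the trisubstituted alkene is too hindered to insert), the binaphthyl wall of CpX selects the Si face of the alkene and so sets the (S) benzylic centre, and protonolysis of the Sc–CH2 bond by the next anisole C–H creates the CH3 group and turns the cycle over; the closest known reaction types are the non-asymmetric rare-earth-catalysed ortho-C–H alkylation of anisoles with 1-alkenes and the enantioselective C–H alkylation of pyridines with 1-alkenes by chiral half-sandwich scandium catalysts.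

**Step 3**
Reactants: 6 (S)-curcuphenol methyl ether
Product: 8 3-iodo-2-methoxy-4-methyl-1-[(2S)-6-methylhept-5-en-2-yl]benzene, via aryllithium 7 (not isolated)
Conditions: n-BuLi (1.5 equiv), TMEDA (1.5 equiv), Et2O, 0 °C → rt, 4 h; then I2 (1.6 equiv), THF, −78 °C → rt; aq Na2S2O3
Reagents that add atoms: iodine, II
Why: Directed ortho-metalation followed by iodinolysis, in which the methoxy group steers n-BuLi/TMEDA to the only free ortho position (the other is blocked by the side chain); the tertiary benzylic C–H and the alkene are not attacked, so the (S) centre is kept and iodine lands between OMe and CH3.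

**Step 4**
Reactants: 8 aryl iodide (2 molecules)
Product: 9 2,2'-dimethoxy-6,6'-dimethyl-3,3'-bis[(2S)-6-methylhept-5-en-2-yl]-1,1'-biphenyl
Conditions: activated Cu powder (6 equiv), neat, 220 °C, 3 h, Ar
Reagents that add atoms: none
Why: Classical Ullmann reductive homocoupling of an ortho-methoxy aryl iodide on copper, the standard entry to 2,2'-dimethoxy-6,6'-dimethylbiphenyls; the neutral conditions leave the alkenes and benzylic centres untouched, and the new axis forms as a mixture of the two atropisomers.

**Step 5**
Reactants: 9 bis(methyl ether)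
Product: 10 6,6'-dimethyl-3,3'-bis[(2S)-6-methylhept-5-en-2-yl]-[1,1'-biphenyl]-2,2'-diol (target)
Conditions: NaSEt (10 equiv), DMF, 150 °C, 6 h; then 1 M HCl, 0 °C
Reagents that add atoms: none
Why: Nucleophilic (SN2) O-demethylation by thiolate at the methyl carbon of the twisted, hindered aryl methyl ethers; no acid is present during the reaction, so the trisubstituted alkenes and the benzylic stereocentres are unaffected.

## Compound list

1 | pent-4-enal | C=CCCC=O | starting material
2 | isopropyltriphenylphosphonium iodide | CC(C)[P+](c1ccccc1)(c1ccccc1)c1ccccc1.[I-] | starting material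
3 | isopropylidenetriphenylphosphorane (ylide) | CC(C)=P(c1ccccc1)(c1ccccc1)c1ccccc1 | intermediate
4 | 6-methylhepta-1,5-diene | C=CCCC=C(C)C | intermediate
5 | 3-methylanisole (1-methoxy-3-methylbenzene) | COc1cccc(C)c1 | starting material
6 | 2-methoxy-4-methyl-1-[(2S)-6-methylhept-5-en-2-yl]benzene ((S)-curcuphenol methyl ether) | CC(C)=CCC[C@H](C)c1ccc(C)cc1OC | intermediate
7 | {2-methoxy-6-methyl-3-[(2S)-6-methylhept-5-en-2-yl]phenyl}lithium | CC(C)=CCC[C@H](C)c1ccc(C)c([Li])c1OC | intermediate
8 | 3-iodo-2-methoxy-4-methyl-1-[(2S)-6-methylhept-5-en-2-yl]benzene | CC(C)=CCC[C@H](C)c1ccc(C)c(I)c1OC | intermediate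
9 | 2,2'-dimethoxy-6,6'-dimethyl-3,3'-bis[(2S)-6-methylhept-5-en-2-yl]-1,1'-biphenyl | CC(C)=CCC[C@H](C)c1ccc(C)c(-c2c(C)ccc([C@@H](C)CCC=C(C)C)c2OC)c1OC | intermediate
10 | 6,6'-dimethyl-3,3'-bis[(2S)-6-methylhept-5-en-2-yl]-[1,1'-biphenyl]-2,2'-diol | CC(C)=CCC[C@H](C)c1ccc(C)c(-c2c(C)ccc([C@@H](C)CCC=C(C)C)c2O)c1O | target

## Step count and risks

Total steps: 5. Longest linear sequence: 5 steps (1 and 2 → 4 → 6 → 8 → 9 → 10); 3-methylanisole 5 enters at step 2.

**Step 2 (the proposed new C–H alkylation).**
- Risks: insufficient enantioselectivity, alkylation at the flanked ortho position of 5, over-alkylation of 6 at its remaining flanked ortho position, or catalyst deactivation by the ether.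
- The sense of induction is not predictable with certainty; one calibration run settles which hand of the CpX ligand is used.
- The ee is measured on 6 by chiral HPLC. The later dimerisation upgrades it, because the heterochiral dimer is a separable diastereomer.
- Fallback (known chemistry), setting out from 5 and returning at 6: 5 is lithiated at its less hindered ortho position (n-BuLi, TMEDA, Et2O) to (2-methoxy-4-methylphenyl)lithium F1. B(OMe)3 and then aqueous HCl give (2-methoxy-4-methylphenyl)boronic acid F2, which is crystallised free of the minor isomer and is also a catalogue compound. Hayashi–Miyaura 1,4-addition of F2 to ethyl (E)-crotonate with Rh(acac)(C2H4)2/(R)-BINAP (the ligand antipode that delivers the (S) ester) in dioxane/H2O at 100 °C gives ethyl (3S)-3-(2-methoxy-4-methylphenyl)butanoate F3. LiAlH4 in THF reduces it to (3S)-3-(2-methoxy-4-methylphenyl)butan-1-ol F4. I2, PPh3 and imidazole give 1-[(2S)-4-iodobutan-2-yl]-2-methoxy-4-methylbenzene F5. Copper-catalysed coupling of F5 with (CH3)2C=CHMgBr (Li2CuCl4 cat., THF, −20 °C → rt) gives 6.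

**Step 3 (methoxy-directed lithiation at the flanked position).**
- Risks: slow or incomplete metalation next to CH3 with the weak methoxy director, and competing allylic metalation.
- Fallback, setting out from 6 and returning at 10: NaSEt in DMF at 150 °C gives (S)-curcuphenol F6. MOMCl and i-Pr2NEt in CH2Cl2 give 2-(methoxymethoxy)-4-methyl-1-[(2S)-6-methylhept-5-en-2-yl]benzene F7, which carries a much stronger, chelating director. n-BuLi/TMEDA in THF at 0 °C gives {2-(methoxymethoxy)-6-methyl-3-[(2S)-6-methylhept-5-en-2-yl]phenyl}lithium F8, and I2 converts it into 3-iodo-2-(methoxymethoxy)-4-methyl-1-[(2S)-6-methylhept-5-en-2-yl]benzene F9. Ullmann coupling (activated Cu powder, DMF, 150 °C) gives 2,2'-bis(methoxymethoxy)-6,6'-dimethyl-3,3'-bis[(2S)-6-methylhept-5-en-2-yl]-1,1'-biphenyl F10. HCl in MeOH at rt removes both acetals to give 10.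

**Step 4 (Ullmann coupling to a tetra-ortho-substituted biaryl).**
- Risks: low conversion, or proto-deiodination back to 6 at 220 °C.
- Fallback, setting out from 6 and 8 and returning at 9: 6 is lithiated as in step 3 to aryllithium 7. ZnCl2 in THF converts it into chlorido{2-methoxy-6-methyl-3-[(2S)-6-methylhept-5-en-2-yl]phenyl}zinc F11. Negishi cross-coupling of F11 with iodide 8 (Pd2(dba)3/RuPhos, THF/NMP, 70 °C) gives 9 under mild conditions.

## Further compounds

F1 | step 2 | (2-methoxy-4-methylphenyl)lithium | [Li]c1ccc(C)cc1OC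
F2 | step 2 | (2-methoxy-4-methylphenyl)boronic acid | OB(O)c1ccc(C)cc1OC
F3 | step 2 | ethyl (3S)-3-(2-methoxy-4-methylphenyl)butanoate | CCOC(=O)C[C@H](C)c1ccc(C)cc1OC
F4 | step 2 | (3S)-3-(2-methoxy-4-methylphenyl)butan-1-ol | OCC[C@H](C)c1ccc(C)cc1OC
F5 | step 2 | 1-[(2S)-4-iodobutan-2-yl]-2-methoxy-4-methylbenzene | ICC[C@H](C)c1ccc(C)cc1OC
F6 | step 3 | (S)-curcuphenol (5-methyl-2-[(2S)-6-methylhept-5-en-2-yl]phenol) | CC(C)=CCC[C@H](C)c1ccc(C)cc1O
F7 | step 3 | 2-(methoxymethoxy)-4-methyl-1-[(2S)-6-methylhept-5-en-2-yl]benzene | CC(C)=CCC[C@H](C)c1ccc(C)cc1OCOC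
F8 | step 3 | {2-(methoxymethoxy)-6-methyl-3-[(2S)-6-methylhept-5-en-2-yl]phenyl}lithium | CC(C)=CCC[C@H](C)c1ccc(C)c([Li])c1OCOC
F9 | step 3 | 3-iodo-2-(methoxymethoxy)-4-methyl-1-[(2S)-6-methylhept-5-en-2-yl]benzene | CC(C)=CCC[C@H](C)c1ccc(C)c(I)c1OCOC
F10 | step 3 | 2,2'-bis(methoxymethoxy)-6,6'-dimethyl-3,3'-bis[(2S)-6-methylhept-5-en-2-yl]-1,1'-biphenyl | CC(C)=CCC[C@H](C)c1ccc(C)c(-c2c(C)ccc([C@@H](C)CCC=C(C)C)c2OCOC)c1OCOC
F11 | step 4 | chlorido{2-methoxy-6-methyl-3-[(2S)-6-methylhept-5-en-2-yl]phenyl}zinc | CC(C)=CCC[C@H](C)c1ccc(C)c([Zn]Cl)c1OC
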